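Maple carries more partner than oak, 3.80 mM against 1.20 mM, on the same charge of starting material.

    starting material + catalyst → catalyst + intermediate (k1 = 2600 M⁻¹ s⁻¹)
    partner + catalyst + intermediate ⇌ catalyst + target (K2 = 4900 M⁻¹, k2 = 1.6 × 10⁶ M⁻² s⁻¹)
    partner + target → over-reaction product (k3 = 0.51 M⁻¹ s⁻¹)

| flask | starting material | partner | catalyst | time |
|---|---|---|---|---|
| oak | 0.50 mM | 1.20 mM | 13 µM | 2.5 min |
| maple | 0.50 mM | 3.80 mM | 13 µM | 2.5 min |

- which of these there is most of at the end, counted by the starting material in it, oak (starting material / target / intermediate / over-reaction product)
- which of these there is most of at the end, counted by the starting material in it, maple (starting material / target / intermediate / over-reaction product)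
- how much there is at the end of the one of these that leads, in percent of the starting material charged: oak
- how much there is at the end of the one of these that leads, in percent of the starting material charged: maple

Starting material is the smaller charge, the limiting reagent, so I write its balance: what was charged stands as starting material, intermediate, target or over-reaction product. I turn the settings one at a time.

Catalyst: the half-life of starting material by the first step alone is 0.34 min, shorter than the time, so 0.628% of it is left. Catalyst stands on both sides of the second step, so it hurries that step and leaves its balance as it is.

Partner: with one equivalent spent, [partner] in oak is 0.700 mM, and the equilibrium constant 4900 M⁻¹ times this gives 3.43. This is the split, the ratio of target to intermediate at the balance of the second step. More starting material spends more partner and so shrinks the split.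

Time: in oak the forward half-life of intermediate, 0.46 min, is shorter than the time, but it counts the forward rate alone, with the way back left out, so reckoning with the balance as reached is a rough assumption of mine. The half-life of target by the third step, 19 min, is longer than the time, so I let target decay at the rate constant 0.51 M⁻¹ s⁻¹ times [partner] over the whole time, and 94.8% survives in oak.

On that assumption, I reckon target as split/(1 + split) times the surviving part. In oak target leads at 73.4%. In maple the split is larger, 16.2, but the surviving part is smaller, 77.7%, so target leads at 73.2%, level with oak.

The forecast differs from me on that point: it gives target at 71% (66% to 76%) in oak and target at 76% (71% to 81%) in maple, saying “the extra partner pushes the equilibrium much further towards target”.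

The simulation gives target at 71.2% in oak and target at 78.0% in maple, so maple stands 6.8 percentage points higher. For maple, with each setting moved alone by the same factor, the order is time (4.5 points), then partner (3.8 points), then catalyst (0.97 points), then starting material (0.31 points). A neighbour of oak charged with 2.0 mM of partner has a split of 7.35 against 3.43 in oak, and 89.2% surviving, so I reckon target at 78.5%. That neighbour ends with intermediate at 13.0%, over-reaction product at 6.88% and target at 79.5%.

The constants used here are assumed; the result is computed.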